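## Analysis of the target

The target is a furofuran lignan: a 3,7-dioxabicyclo[3.3.0]octane in which two tetrahydrofuran rings share the C8–C8' bond. In lignan numbering, ring A is C7–O–C9'–C8'–C8 and ring B is C7'–O–C9–C8–C8'. Ar1 (4-hydroxy-3-methoxyphenyl) sits on C7 and Ar2 (3-hydroxy-4,5-dimethoxyphenyl) on C7'. The four contiguous stereocentres are 7S, 8R, 8'R, 7'S: the ring fusion is cis and each aryl group is cis to its neighbouring bridgehead hydrogen, so both aryl groups lie on the convex (exo) face. The skeleton is C2-symmetric but the aryl groups differ, so a dimerisation of one half is not available and the two halves have to be told apart from the start. Both benzylic C–O bonds ionise under acid (C7, para to a free phenol, most easily) and are cleaved by hydrogenolysis, and the phenols are oxidisable; the late steps must therefore be neutral or basic and non-reductive at benzylic carbon. The difficulty is to set four stereocentres in one enantiomer on a framework that keeps no functional handle other than two ether oxygens. The route rests on one feature: the C7–O–C9' segment of ring A is the carbonyl ylide of the Ar1 aldehyde and a methylene group, and the C8–C8' bond it must bridge is the alkene of ring B once C9 is raised to a lactone carbonyl, i.e. a butenolide that carries C7' as its only stereocentre.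

## Retrosynthetic reasoning

**17 to 16.** The two phenols are unmasked last. The protecting group must survive fluoride (no silyl ethers), an acid chloride (no acetal-type groups) and hydride (no esters). It must also leave without acid or hydrogenolysis, because the benzylic ethers of the furofuran would not tolerate either. Allyl ethers, removed by palladium-catalysed allyl transfer to an amine, meet all of these, so target 17 is traced back to the bis(allyl ether) 16.

**16 to 14 to 13.** In ring B the C9–O bond is cut, not the benzylic C7'–O bond. In the forward direction the oxygen on C7' is then the nucleophile towards an activated C9, and C7' never becomes a cation. This leads to diol 14, closed through its primary sulfonate 15. Diol 14 is the hydride-reduction product of lactone 13. Writing C9 as a carbonyl keeps ring B closed and rigid, and it turns the C8–C8' bond into an electron-poor alkene one step further back.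

**13 to 11 and 12.** Ring A is removed in one operation by cutting C7–C8 and C9'–C8'. This leaves butenolide 11, which holds Ar2 and the stereocentre C7', and the three-atom unit C7–O–C9', the carbonyl ylide 12. No other cut of ring A creates two C–C bonds and three stereocentres (C7, C8, C8') at once from an aldehyde-derived dipole and a simple lactone. The forward reaction must join C9' to the β-carbon and C7 to the α-carbon, add to the face opposite Ar2, and place Ar1 exo.

**12 to 5 to 4 to 2 and 3, 2 to 1.** Ylide 12 cannot be stored. It is released from chloro ether 5 by loss of chloride from C7 and of the silyl group from C9'. Chloro ether 5 comes from the symmetric acetal 4, so that cleavage by an acid chloride can give only one chloro ether; a mixed acetal would give two. Acetal 4 is made from aldehyde 2 and two molecules of (trimethylsilyl)methanol 3, and 2 is the allyl ether of vanillin 1.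

**11 to 10 to 9 to 7 and 8, 7 to 6.** Opening the lactone C–O bond of 11 gives the Z-hydroxy enoate 10, which is the cis-semihydrogenation product of alkynol 9. Cutting the C7'–C(alkyne) bond of 9 gives aldehyde 7 and methyl propiolate 8. This catalyst-controlled alkynylation is the only point where absolute configuration enters the route. Aldehyde 7 is the allyl ether of 3-hydroxy-4,5-dimethoxybenzaldehyde 6.

## Alternatives that were turned down

**Alternative 1: Michael–aldol on a chiral alkoxybutenolide.**
- Disconnection: C7–C8 and C8'–C7' are cut, leaving a four-carbon C9–C8–C8'–C9' core, the auxiliary-bearing butenolide A1.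
- Key step: the lithiated dithiane A2 (acyl-anion equivalent of the silyl-protected Ar1 aldehyde) adds to the β-carbon of A1 anti to the menthyloxy group, and the enolate is trapped by aldehyde A3 to give the trans-disubstituted acetal-lactone A4.
- For: both C–C bond formations have close analogy in lignan chemistry, and the auxiliary fixes C8 and C8' reliably. The benzylic centres need no control in this step because they are set later in cation-type ring closures that favour the exo aryl.
- Against: no ring closes in the key step. The adduct still needs dithiane hydrolysis, reduction of ketone, lactone and acetal, a double cyclisation and desilylation. Aryl silyl ethers are exposed to an aryl-stabilised carbanion and to LiAlH4, which can cleave them. The final closure at C7' needs ionisation next to an aryl group whose para-methoxy group is twisted out of conjugation by two ortho substituents. The auxiliary and the sulfur unit are stoichiometric waste.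
- Comparison: on precedent, on control of C7 and on step count (about eight operations) this alternative matches or beats the chosen route. The chosen route offers in exchange catalytic control of absolute configuration, formation of ring A and three stereocentres in one operation, a single carbonyl to reduce, and a C7' centre that is never ionised.

**Alternative 2: double asymmetric transfer hydrogenation and bis-lactonisation.**
- Disconnection: both benzylic C–O bonds (C7–O and C7'–O) are cut and C9 and C9' are written as esters, giving the diaroylsuccinate A5.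
- Key step: RuCl(p-cymene)[(S,S)-TsDPEN] (divalent ruthenium) with formic acid and triethylamine reduces both aryl ketones, and each new carbinol lactonises onto the ester of the other half to give the cis-fused bis-lactone A6.
- For: it is highly convergent. One catalyst with a well-understood sense of induction sets C7 and C7', and the epimerisable α-carbons allow a dynamic resolution that folds the bicycle in the same flask.
- Against: the unsymmetrical A5 requires a cross-coupling of two different aroylacetate units, and as a 1,4-diketone it is prone to furan formation. The dynamic resolution must match at two ketones and two labile α-centres at once. Afterwards both C9 and C9' are carbonyls: either the bicycle is taken apart by hydride and rebuilt, or two lactols are reduced with Lewis acid and silane on acid-sensitive benzylic ethers.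
- Comparison: this alternative is stronger in convergence and in catalytic control of both benzylic centres. The chosen route has the lower redox burden, since its one carbonyl is the activating group of the dipolarophile and C9' enters at the correct oxidation level, and it avoids an unsymmetrical tetracarbonyl substrate.

**Alternative 3: late benzylic C–H oxidation closing ring B.**
- Disconnection: the C7'–O bond is cut to a C7' methylene group, giving the ring-A tetrahydrofuran A7 with a free C9 hydroxyl.
- Key step: DDQ removes hydride from C7' and the C9 hydroxyl captures the cation from the exo face to give A8.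
- For: ring B closes without a leaving group or redox adjustment, C7' is set by intramolecular capture, and the pivalate on Ar1 is there to deactivate the C7–H bond.
- Against: the C7' methylene is attached to an aryl group whose para-methoxy group is out of plane, so hydride abstraction there is slow. The ether C–H bonds at C7 of A7 and, once formed, at C7' of A8 are the more hydridic sites, so site selectivity and over-oxidation are real concerns. The precursor A7 already contains C7, C8 and C8' and needs its own enantioselective synthesis, so the stereochemical problem is moved rather than solved. The orthogonal protecting groups add steps.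
- Comparison: this alternative is stronger in atom economy of the ring-B closure. The chosen route is shorter overall and builds ring B first around a catalyst-set C7', then ring A with three stereocentres in one step.

Key step: step 7

Assumption: the dinuclear zinc catalyst from (S,S)-ProPhenol is taken to deliver the alkynyl group to the Si face of aldehyde 7, giving the R carbinol. The sense is checked on the first run by Mosher ester analysis, and the antipodal ligand is used if the S carbinol forms.

## Route

Step 1
Reactants: 1 vanillin (4-hydroxy-3-methoxybenzaldehyde)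
Product: 2 4-(allyloxy)-3-methoxybenzaldehyde
Conditions: allyl bromide (1.2 equiv), K2CO3, DMF, rt to 50 °C
Reagents that add atoms: allyl bromide, C=CCBr
Why: Williamson ether synthesis; the phenoxide is alkylated cleanly by the allylic bromide and the aldehyde is inert to carbonate.

Step 2
Reactants: 2 4-(allyloxy)-3-methoxybenzaldehyde, 3 (trimethylsilyl)methanol
Product: 4 1-(allyloxy)-4-{bis[(trimethylsilyl)methoxy]methyl}-2-methoxybenzene (the bis[(trimethylsilyl)methyl] acetal of 2)
Conditions: 3 (2.5 equiv), PPTS (cat.), benzene, reflux, Dean–Stark; Et3N quench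
Reagents that add atoms: none
Why: Acid-catalysed acetalisation driven by azeotropic removal of water; the α-silyl alcohol has no pathway for elimination or desilylation under mild acid, and the symmetric acetal is chosen so that the next step can give only one chloro ether.

Step 3
Reactants: 4 1-(allyloxy)-4-{bis[(trimethylsilyl)methoxy]methyl}-2-methoxybenzene
Product: 5 1-(allyloxy)-4-{chloro[(trimethylsilyl)methoxy]methyl}-2-methoxybenzene (racemic α-chloro ether)
Conditions: AcCl (1.05 equiv), ZnBr2 (0.1 mol%), CH2Cl2, 0 °C to rt; volatiles removed, used crude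
Reagents that add atoms: acetyl chloride, CC(=O)Cl
Why: Cleavage of an acetal by an acid chloride: O-acylation and loss of (trimethylsilyl)methyl acetate give an oxocarbenium ion stabilised by the para-allyloxy group, which chloride captures; the stereocentre formed is racemic and becomes planar in the key step.

Step 4
Reactants: 6 3-hydroxy-4,5-dimethoxybenzaldehyde
Product: 7 3-(allyloxy)-4,5-dimethoxybenzaldehyde
Conditions: allyl bromide (1.2 equiv), K2CO3, DMF, rt to 50 °C
Reagents that add atoms: allyl bromide, C=CCBr
Why: Williamson ether synthesis, as in step 1.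

Step 5
Reactants: 7 3-(allyloxy)-4,5-dimethoxybenzaldehyde, 8 methyl propiolate
Product: 9 methyl (4R)-4-[3-(allyloxy)-4,5-dimethoxyphenyl]-4-hydroxybut-2-ynoate
Conditions: 8 (3 equiv), Me2Zn (3 equiv), (S,S)-ProPhenol (10 mol%), toluene, 0 °C; then 7, 4 °C; aq. NH4Cl
Reagents that add atoms: none
Why: Catalytic asymmetric alkynylation of an aryl aldehyde by a zinc alkynylide held in a chiral dinuclear zinc–ProPhenol complex; C7' is set here by catalyst control (Si-face delivery, R because alkynyl outranks aryl in the CIP order), and the allyl ether and ester are inert to the organozinc.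

Step 6
Reactants: 9 methyl (4R)-4-[3-(allyloxy)-4,5-dimethoxyphenyl]-4-hydroxybut-2-ynoate
Product: 11 (5S)-5-[3-(allyloxy)-4,5-dimethoxyphenyl]furan-2(5H)-one, via Z-hydroxy enoate 10 (not isolated)
Conditions: H2 (1 atm, stopped at 1 equiv uptake), Pd/CaCO3 poisoned with Pb(OAc)2 (Lindlar catalyst), quinoline, EtOAc, rt; filter; then PPTS (cat.), CH2Cl2, rt
Reagents that add atoms: none
Why: cis-Semihydrogenation on the poisoned palladium surface gives the Z-enoate, in which the hydroxyl is held next to the ester, so lactonisation to the five-membered ring follows readily; the electron-poor alkyne binds the catalyst much more strongly than the terminal alkene of the allyl ether, which is why the uptake is stopped at one equivalent. C7' is untouched (the descriptor changes from R to S only because the alkene carbon ranks below aryl).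

Step 7
Reactants: 5 1-(allyloxy)-4-{chloro[(trimethylsilyl)methoxy]methyl}-2-methoxybenzene (2.5 equiv), 11 (5S)-5-[3-(allyloxy)-4,5-dimethoxyphenyl]furan-2(5H)-one
Product: 13 (3S,3aR,6S,6aS)-6-[4-(allyloxy)-3-methoxyphenyl]-3-[3-(allyloxy)-4,5-dimethoxyphenyl]tetrahydro-1H,3H-furo[3,4-c]furan-1-one (cis-fused, both aryl groups exo; 7S,8S,7'S,8'R in lignan numbering), via carbonyl ylide 12 (not isolated)
Conditions: CsF (flame-dried, 5 equiv), MeCN, 0 °C to rt; 5 added over 4 h
Reagents that add atoms: none
Why: Chloride leaves 5 to give an oxocarbenium ion stabilised by the para-allyloxy group of Ar1, and attack of fluoride on silicon completes a 1,3-elimination to the non-stabilised carbonyl ylide 12, a nucleophilic 1,3-dipole with its negative charge and larger HOMO coefficient on the CH2 terminus (C9') and oxocarbenium character at C7. The closest known reaction type is this same fluoride-induced 1,3-elimination of α-chloroalkyl (trimethylsilyl)methyl ethers followed by (3+2) dipolar cycloaddition of the ylide to acrylates, fumarates and enones; silylmethylamine-derived azomethine ylides add to butenolides in the same manner. C9' bonds to the β-carbon C8' and C7 to the α-carbon C8 of 11, so ring A (C7–O–C9'–C8'–C8) closes by a suprafacial (3+2) cycloaddition, or in the polar limit by Michael addition followed by collapse of the lactone enolate onto the oxocarbenium carbon; either path can only give the cis ring fusion. C8' and C8 are controlled by C7': the dipole adds to the face of the planar butenolide opposite Ar2, the usual outcome for 5-substituted 2(5H)-furanones. C7 is controlled by the geometry of approach: with Ar1 in the outside position of the ylide and the ylide oxygen turned away from the lactone ring (exo), Ar1 ends trans to the C9 carbonyl on the convex face, whereas the endo approach would press Ar1 against the lactone carbonyl. The step needs regioselectivity (secured by the polarisation of the dipole by Ar1 and of the alkene by the carbonyl), facial selectivity (secured by Ar2 on C7'), exo selectivity (secured by sterics only) and survival of the acidic C7'–H, for which sparingly soluble CsF, low temperature and slow addition of 5 are chosen.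

Step 8
Reactants: 13 (3S,3aR,6S,6aS)-6-[4-(allyloxy)-3-methoxyphenyl]-3-[3-(allyloxy)-4,5-dimethoxyphenyl]tetrahydro-1H,3H-furo[3,4-c]furan-1-one
Product: 14 {(2S,3R,4R)-2-[4-(allyloxy)-3-methoxyphenyl]-4-[(S)-[3-(allyloxy)-4,5-dimethoxyphenyl](hydroxy)methyl]tetrahydrofuran-3-yl}methanol
Conditions: LiAlH4 (2 equiv), THF, 0 °C; aq. NaOH work-up
Reagents that add atoms: none
Why: Hydride reduction of a lactone to the 1,4-diol; no stereocentre is touched (C8 becomes R only because C9 loses CIP priority), and the allyl aryl ethers and the benzylic ether of ring A are inert.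

Step 9
Reactants: 14 {(2S,3R,4R)-2-[4-(allyloxy)-3-methoxyphenyl]-4-[(S)-[3-(allyloxy)-4,5-dimethoxyphenyl](hydroxy)methyl]tetrahydrofuran-3-yl}methanol
Product: 16 (1S,3aR,4S,6aR)-1-[4-(allyloxy)-3-methoxyphenyl]-4-[3-(allyloxy)-4,5-dimethoxyphenyl]tetrahydro-1H,3H-furo[3,4-c]furan, via primary mesylate 15 (not isolated)
Conditions: MsCl (1.05 equiv), Et3N, CH2Cl2, −20 °C; then KOt-Bu, THF, 0 °C to rt
Reagents that add atoms: none
Why: Selective sulfonylation of the unhindered primary hydroxyl, then intramolecular Williamson etherification (5-exo-tet) by the C7' alkoxide; the C7'–O bond is never broken, so its configuration is retained, and the cis-fused bicycle is the only ring that can form.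

Step 10
Reactants: 16 (1S,3aR,4S,6aR)-1-[4-(allyloxy)-3-methoxyphenyl]-4-[3-(allyloxy)-4,5-dimethoxyphenyl]tetrahydro-1H,3H-furo[3,4-c]furan
Product: 17 4-[(1S,3aR,4S,6aR)-4-(3-hydroxy-4,5-dimethoxyphenyl)tetrahydro-1H,3H-furo[3,4-c]furan-1-yl]-2-methoxyphenol (target, CNP0324902.1)
Conditions: Pd(PPh3)4 (5 mol%, zerovalent palladium), morpholine (10 equiv), THF, rt
Reagents that add atoms: none
Why: Tsuji–Trost-type deallylation: oxidative addition of zerovalent palladium to each allyl aryl ether gives a π-allyl complex and the phenoxide, and morpholine takes up the allyl group; the neutral conditions leave both benzylic ethers and all four stereocentres untouched.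

## Compound list

1 | vanillin (4-hydroxy-3-methoxybenzaldehyde) | COc1cc(C=O)ccc1O | starting material
2 | 4-(allyloxy)-3-methoxybenzaldehyde | COc1cc(C=O)ccc1OCC=C | intermediate
3 | (trimethylsilyl)methanol | C[Si](C)(C)CO | starting material
4 | 1-(allyloxy)-4-{bis[(trimethylsilyl)methoxy]methyl}-2-methoxybenzene | COc1cc(C(OC[Si](C)(C)C)OC[Si](C)(C)C)ccc1OCC=C | intermediate
5 | 1-(allyloxy)-4-{chloro[(trimethylsilyl)methoxy]methyl}-2-methoxybenzene (racemic) | COc1cc(C(Cl)OC[Si](C)(C)C)ccc1OCC=C | intermediate
6 | 3-hydroxy-4,5-dimethoxybenzaldehyde | COc1cc(C=O)cc(O)c1OC | starting material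
7 | 3-(allyloxy)-4,5-dimethoxybenzaldehyde | COc1cc(C=O)cc(OCC=C)c1OC | intermediate
8 | methyl propiolate | C#CC(=O)OC | starting material
9 | methyl (4R)-4-[3-(allyloxy)-4,5-dimethoxyphenyl]-4-hydroxybut-2-ynoate | COC(=O)C#C[C@H](O)c1cc(OCC=C)c(OC)c(OC)c1 | intermediate
10 | methyl (2Z,4S)-4-[3-(allyloxy)-4,5-dimethoxyphenyl]-4-hydroxybut-2-enoate (formed in the flask, not isolated) | COC(=O)/C=C\[C@H](O)c1cc(OCC=C)c(OC)c(OC)c1 | intermediate
11 | (5S)-5-[3-(allyloxy)-4,5-dimethoxyphenyl]furan-2(5H)-one | O=C1C=C[C@@H](c2cc(OCC=C)c(OC)c(OC)c2)O1 | intermediate
12 | carbonyl ylide Ar1–CH=O(+)–CH2(−), [4-(allyloxy)-3-methoxybenzylidene]oxonium methylide (formed in the flask, not isolated) | COc1cc(C=[O+][CH2-])ccc1OCC=C | intermediate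
13 | (3S,3aR,6S,6aS)-6-[4-(allyloxy)-3-methoxyphenyl]-3-[3-(allyloxy)-4,5-dimethoxyphenyl]tetrahydro-1H,3H-furo[3,4-c]furan-1-one | COc1cc([C@H]2OC[C@H]3[C@@H]2C(=O)O[C@@H]3c2cc(OCC=C)c(OC)c(OC)c2)ccc1OCC=C | intermediate
14 | {(2S,3R,4R)-2-[4-(allyloxy)-3-methoxyphenyl]-4-[(S)-[3-(allyloxy)-4,5-dimethoxyphenyl](hydroxy)methyl]tetrahydrofuran-3-yl}methanol | COc1cc([C@H]2OC[C@@H]([C@@H]2CO)[C@H](O)c2cc(OCC=C)c(OC)c(OC)c2)ccc1OCC=C | intermediate
15 | {(2S,3R,4R)-2-[4-(allyloxy)-3-methoxyphenyl]-4-[(S)-[3-(allyloxy)-4,5-dimethoxyphenyl](hydroxy)methyl]tetrahydrofuran-3-yl}methyl methanesulfonate (formed in the flask, not isolated) | COc1cc([C@H]2OC[C@@H]([C@@H]2COS(C)(=O)=O)[C@H](O)c2cc(OCC=C)c(OC)c(OC)c2)ccc1OCC=C | intermediate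
16 | (1S,3aR,4S,6aR)-1-[4-(allyloxy)-3-methoxyphenyl]-4-[3-(allyloxy)-4,5-dimethoxyphenyl]tetrahydro-1H,3H-furo[3,4-c]furan | COc1cc([C@H]2OC[C@H]3[C@@H]2CO[C@@H]3c2cc(OCC=C)c(OC)c(OC)c2)ccc1OCC=C | intermediate
17 | 4-[(1S,3aR,4S,6aR)-4-(3-hydroxy-4,5-dimethoxyphenyl)tetrahydro-1H,3H-furo[3,4-c]furan-1-yl]-2-methoxyphenol | COc1cc([C@H]2OC[C@H]3[C@@H]2CO[C@@H]3c2cc(O)c(OC)c(OC)c2)ccc1O | target

## Step count and least certain steps

Total step count: 10. Longest linear sequence: 7 steps (steps 4, 5, 6, 7, 8, 9, 10 from 6; the Ar1 branch, steps 1, 2, 3, joins at step 7 and is equally long).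

**Step 7 (key step).** Three things can go wrong. Fluoride may remove the acidic C7' proton of the butenolide, which would erode the enantiomeric purity or shift the double bond out of conjugation with the carbonyl. The exo/endo preference at C7 rests on sterics alone and may be low. The ylide may close to the oxirane or dimerise faster than it adds, which would cost conversion.
Fallback (sets out from aldehydes 2 and 7, returns at 16): ring A and ring B are built by the classical conjugate addition–aldol sequence instead. Aldehyde 2 is converted with propane-1,3-dithiol and BF3·OEt2 into 2-[4-(allyloxy)-3-methoxyphenyl]-1,3-dithiane F1. F1 is deprotonated with n-BuLi in THF at −78 °C and added to the β-carbon of the commercially available (5R)-5-menthyloxy-2(5H)-furanone A1, anti to the menthyloxy group. The lactone enolate is trapped with aldehyde 7 to give the trans-disubstituted acetal-lactone F2 as a mixture of carbinol epimers. Hydrolysis of the dithiane (MeI, CaCO3, aq. MeCN) gives the aryl ketone F3. LiAlH4 reduces the ketone, the lactone and the masked aldehyde, releasing menthol, to the tetraol F4. MsCl in pyridine ionises both para-alkoxybenzylic carbinols, and each primary hydroxyl captures its cation from the exo face, closing rings A and B to give 16. C8 and C8' come from the auxiliary, and C7 and C7' from the exo-selective closures.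

**Step 3.** The para-alkoxy-stabilised α-chloro ether ionises very easily, so hydrolysis back to the aldehyde or self-condensation during concentration is the likely failure.
Fallback (sets out from 4, returns at 13): the chloride is bypassed. Acetal 4 is ionised in MeCN/CH2Cl2 at −40 °C with Me3SiOTf to the oxocarbenium triflate F5. This solution is added to butenolide 11 and CsF, where desilylation gives the same ylide 12 and then 13. The analogy is the activation of N-(alkoxymethyl)-N-(silylmethyl)amines as azomethine ylide precursors.

**Step 6.** Over-reduction is the risk: saturation of the terminal alkene of the allyl ether, or of the new enoate double bond, once the alkyne is consumed.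
Fallback (sets out from 7, returns at 11): the butenolide is made without any hydrogenation. A Stetter reaction of 7 with methyl acrylate (3-benzyl-5-(2-hydroxyethyl)-4-methylthiazolium chloride, Et3N, EtOH, 80 °C) gives the γ-keto ester F6. Transfer hydrogenation with RuCl(p-cymene)[(S,S)-TsDPEN] (divalent ruthenium) and HCO2H/Et3N gives the S hydroxy ester F7, which lactonises on acidic work-up to the saturated lactone F8. α-Selenenylation (LiN(i-Pr)2, then PhSeBr, THF, −78 °C) gives the selenide F9. Oxidation with H2O2 and pyridine gives the selenoxide F10, which undergoes syn-elimination to 11.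

**Step 5.** Insufficient enantioselectivity, or the opposite sense of induction, would carry through to every later compound.
Fallback (sets out from 7 and 8, returns at 9): the addition is run without a chiral ligand (LiN(SiMe3)2, THF, −78 °C) to give the racemic alkynol F11. F11 is resolved with Burkholderia cepacia lipase and vinyl acetate in t-BuOMe. By the Kazlauskas rule (aryl large, alkynyl medium) the S enantiomer is acylated to the acetate F12, and the unreacted R alcohol is 9.

**Step 9.** Competing sulfonylation of the benzylic C7' hydroxyl would open a cationic pathway at C7' and put its configuration at risk, and double sulfonylation would waste material.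
Fallback (sets out from 13, returns at 16): the lactone is taken to the ether without opening ring B. i-Bu2AlH in CH2Cl2 at −78 °C gives the lactol F13. Et3SiH with BF3·OEt2 at −78 °C reduces the lactol through the C9 oxocarbenium ion to 16. At this temperature that ion forms much faster than either benzylic ether ionises, and C7' is never involved.

## Further compounds

F1 | step 7 | 2-[4-(allyloxy)-3-methoxyphenyl]-1,3-dithiane | COc1cc(C2SCCCS2)ccc1OCC=C
F2 | step 7 | (3S,4R,5R)-4-{2-[4-(allyloxy)-3-methoxyphenyl]-1,3-dithian-2-yl}-3-{[3-(allyloxy)-4,5-dimethoxyphenyl](hydroxy)methyl}-5-[(1R,2S,5R)-menthyloxy]dihydrofuran-2(3H)-one (trans-disubstituted acetal-lactone, carbinol epimers) | COc1cc(C2(SCCCS2)[C@H]3[C@H](O[C@@H]4C[C@H](C)CC[C@H]4C(C)C)OC(=O)[C@@H]3C(O)c3cc(OCC=C)c(OC)c(OC)c3)ccc1OCC=C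
F3 | step 7 | 4-[4-(allyloxy)-3-methoxybenzoyl]-3-{[3-(allyloxy)-4,5-dimethoxyphenyl](hydroxy)methyl}-5-[(1R,2S,5R)-menthyloxy]dihydrofuran-2(3H)-one (trans, aryl ketone) | COc1cc(C(=O)[C@H]3[C@H](O[C@@H]4C[C@H](C)CC[C@H]4C(C)C)OC(=O)[C@@H]3C(O)c3cc(OCC=C)c(OC)c(OC)c3)ccc1OCC=C
F4 | step 7 | (2R,3R)-1-[4-(allyloxy)-3-methoxyphenyl]-4-[3-(allyloxy)-4,5-dimethoxyphenyl]-2,3-bis(hydroxymethyl)butane-1,4-diol (carbinol epimers at C1 and C4) | COc1cc(C(O)[C@@H](CO)[C@H](CO)C(O)c2cc(OCC=C)c(OC)c(OC)c2)ccc1OCC=C
F5 | step 3 | [4-(allyloxy)-3-methoxybenzylidene][(trimethylsilyl)methyl]oxonium trifluoromethanesulfonate | COc1cc(C=[O+]C[Si](C)(C)C)ccc1OCC=C.[O-]S(=O)(=O)C(F)(F)F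
F6 | step 6 | methyl 4-[3-(allyloxy)-4,5-dimethoxyphenyl]-4-oxobutanoate | COC(=O)CCC(=O)c1cc(OCC=C)c(OC)c(OC)c1
F7 | step 6 | methyl (4S)-4-[3-(allyloxy)-4,5-dimethoxyphenyl]-4-hydroxybutanoate | COC(=O)CC[C@H](O)c1cc(OCC=C)c(OC)c(OC)c1
F8 | step 6 | (5S)-5-[3-(allyloxy)-4,5-dimethoxyphenyl]dihydrofuran-2(3H)-one | O=C1CC[C@@H](c2cc(OCC=C)c(OC)c(OC)c2)O1
F9 | step 6 | (5S)-5-[3-(allyloxy)-4,5-dimethoxyphenyl]-3-(phenylselanyl)dihydrofuran-2(3H)-one (C3 epimers) | O=C1C([Se]c2ccccc2)C[C@@H](c2cc(OCC=C)c(OC)c(OC)c2)O1
F10 | step 6 | (5S)-5-[3-(allyloxy)-4,5-dimethoxyphenyl]-3-(phenylseleninyl)dihydrofuran-2(3H)-one | O=C1C([Se](=O)c2ccccc2)C[C@@H](c2cc(OCC=C)c(OC)c(OC)c2)O1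
F11 | step 5 | methyl 4-[3-(allyloxy)-4,5-dimethoxyphenyl]-4-hydroxybut-2-ynoate (racemic) | COC(=O)C#CC(O)c1cc(OCC=C)c(OC)c(OC)c1
F12 | step 5 | methyl (4S)-4-acetoxy-4-[3-(allyloxy)-4,5-dimethoxyphenyl]but-2-ynoate | COC(=O)C#C[C@@H](OC(C)=O)c1cc(OCC=C)c(OC)c(OC)c1
F13 | step 9 | (3S,3aR,6S,6aS)-6-[4-(allyloxy)-3-methoxyphenyl]-3-[3-(allyloxy)-4,5-dimethoxyphenyl]tetrahydro-1H,3H-furo[3,4-c]furan-1-ol (lactol, anomers) | COc1cc([C@H]2OC[C@H]3[C@@H]2C(O)O[C@@H]3c2cc(OCC=C)c(OC)c(OC)c2)ccc1OCC=C
A1 | alternative 1 | (5R)-5-[(1R,2S,5R)-menthyloxy]furan-2(5H)-one | O=C1C=C[C@H](O[C@@H]2C[C@H](C)CC[C@H]2C(C)C)O1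
A2 | alternative 1 | 2-[4-(tert-butyldimethylsilyloxy)-3-methoxyphenyl]-1,3-dithiane | COc1cc(C2SCCCS2)ccc1O[Si](C)(C)C(C)(C)C
A3 | alternative 1 | 3-(tert-butyldimethylsilyloxy)-4,5-dimethoxybenzaldehyde | COc1cc(C=O)cc(O[Si](C)(C)C(C)(C)C)c1OC
A4 | alternative 1 | trans-disubstituted acetal-lactone from dithiane addition and aldol trapping (bis-silyl ether) | COc1cc(C2(SCCCS2)[C@H]3[C@H](O[C@@H]4C[C@H](C)CC[C@H]4C(C)C)OC(=O)[C@@H]3[C@H](O)c3cc(O[Si](C)(C)C(C)(C)C)c(OC)c(OC)c3)ccc1O[Si](C)(C)C(C)(C)C
A5 | alternative 2 | dimethyl 2-[4-(tert-butyldimethylsilyloxy)-3-methoxybenzoyl]-3-[3-(tert-butyldimethylsilyloxy)-4,5-dimethoxybenzoyl]succinate (stereoisomer mixture) | COC(=O)C(C(=O)c1ccc(O[Si](C)(C)C(C)(C)C)c(OC)c1)C(C(=O)c1cc(O[Si](C)(C)C(C)(C)C)c(OC)c(OC)c1)C(=O)OC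
A6 | alternative 2 | di-exo cis-fused bis-lactone (bis-silyl ether) | COc1cc([C@H]2OC(=O)[C@H]3[C@@H]2C(=O)O[C@@H]3c2cc(O[Si](C)(C)C(C)(C)C)c(OC)c(OC)c2)ccc1O[Si](C)(C)C(C)(C)C
A7 | alternative 3 | ring-A tetrahydrofuran with C7' methylene and free C9 hydroxyl (Ar1 pivalate, Ar2 silyl ether) | COc1cc([C@H]2OC[C@H](Cc3cc(O[Si](C)(C)C(C)(C)C)c(OC)c(OC)c3)[C@@H]2CO)ccc1OC(=O)C(C)(C)C
A8 | alternative 3 | furofuran with Ar1 as pivalate and Ar2 as silyl ether | COc1cc([C@H]2OC[C@H]3[C@@H]2CO[C@@H]3c2cc(O[Si](C)(C)C(C)(C)C)c(OC)c(OC)c2)ccc1OC(=O)C(C)(C)C
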